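Assumption: positions are cited with elemane numbering (C-5 carries the isopropenyl-derived group, C-6 the ester, C-7/C-8 the lactone, C-9 the hydroxyl, C-10 the quaternary carbon, C-1/C-2 the oxirane), β is the face of the C-10 methyl, and all starting materials are bought.

**Retrosynthetic overview**
1. The oxirane and the enal are made last: hydroxyl-directed epoxidation of a C-10 vinyl group and allylic oxidation of the C-5 isopropenyl group.
2. The α-methylene lactone (last ring formed) comes from Pd cyclocarbonylation of a trans-ethynyl alcohol, itself from alkynylalane opening of a 7α,8α-epoxy-9α-ol.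
3. C-6/C-9 oxygens come from singlet-oxygen addition to a cyclohexa-1,3-diene, followed by Mitsunobu inversion at C-6 with (S)-2-methylbutanoic acid.
4. Key step: the six-membered carbocycle is made by one-carbon ring expansion (β-oxido-carbenoid 1,2-alkenyl shift) of a cyclopentenone, trapped as the dienyl triflate.
5. The cyclopentenone carries C-5 and C-10, set by a tandem asymmetric conjugate addition/α-vinylation of 2-methylcyclopent-2-enone.

**Route**

Step 1
Reactants: 1 2-methylcyclopent-2-en-1-one; 2 prop-1-en-2-ylmagnesium bromide; 3 bromoethene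
Product: 5 (2S,3S)-2-ethenyl-2-methyl-3-(prop-1-en-2-yl)cyclopentan-1-one, via magnesium enolate 4 (not isolated)
Conditions: Cu(OTf)2 (3 mol %), chiral NHC ligand (enantiomer giving 3S), 2 (1.2 equiv), Et2O, −30 °C; then Pd(dba)2 (3 mol %), Q-Phos (6 mol %), 3 (1.5 equiv), THF, 0 → 25 °C
Reagents that add atoms: none
Why: Proposed new method: Cu/chiral-NHC-catalysed conjugate addition of the alkenyl Grignard sets C-5 under ligand control, and the fully substituted magnesium enolate 4 is intercepted in the same flask by Pd(0)/Q-Phos-catalysed enolate α-alkenylation with vinyl bromide (oxidative addition, enolate transmetalation, C–C reductive elimination anti to the new isopropenyl group), which creates quaternary C-10 with methyl cis to isopropenyl; the closest known reactions are Cu-catalysed conjugate addition with enolate trapping by allyl or alkyl electrophiles and the stand-alone Pd-catalysed α-vinylation of ketone enolates with vinyl bromides.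

Step 2
Reactants: 5 (2S,3S)-2-ethenyl-2-methyl-3-(prop-1-en-2-yl)cyclopentan-1-one
Product: 6 (4S,5S)-5-ethenyl-5-methyl-4-(prop-1-en-2-yl)cyclopent-2-en-1-one
Conditions: IBX (2 equiv), PhF/DMSO 2:1, 70 °C
Reagents that add atoms: none
Why: IBX α,β-dehydrogenation of a ketone (Nicolaou) can only occur on the methylene flank because the other α-carbon is quaternary, so one enone forms and no stereocentre is created.

Step 3
Reactants: 6 (4S,5S)-5-ethenyl-5-methyl-4-(prop-1-en-2-yl)cyclopent-2-en-1-one; 7 dibromomethane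
Product: 10 (5S,6S)-6-ethenyl-6-methyl-5-(prop-1-en-2-yl)cyclohexa-1,3-dien-1-yl trifluoromethanesulfonate, via lithium dibromomethylcarbinolate 8 (not isolated), via lithium dienolate 9 (not isolated)
Conditions: 7, LiTMP, THF, −95 °C, then 6; n-BuLi, −95 → −20 °C; PhNTf2, −78 → 0 °C
Reagents that add atoms: N-phenylbis(trifluoromethanesulfonimide), O=S(=O)(N(c1ccccc1)S(=O)(=O)C(F)(F)F)C(F)(F)F
Why: Nozaki–Yamamoto β-oxido-carbenoid ring enlargement (a semipinacol-type 1,2-shift): LiCHBr2 adds 1,2 to the enone, Br/Li exchange gives the carbenoid, and the alkenyl ring carbon (a better migrating group than the quaternary alkyl carbon) shifts to the carbenoid carbon with loss of LiBr, so the six-membered ring forms as the linear dienolate, whose O-triflation fixes both ring double bonds without touching a stereocentre.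

Step 4
Reactants: 10 (5S,6S)-6-ethenyl-6-methyl-5-(prop-1-en-2-yl)cyclohexa-1,3-dien-1-yl trifluoromethanesulfonate
Product: 11 (5R,6S)-5-ethenyl-5-methyl-6-(prop-1-en-2-yl)cyclohexa-1,3-diene
Conditions: Pd(OAc)2 (5 mol %), PPh3, HCO2H, n-Bu3N, DMF, 40 °C
Reagents that add atoms: none
Why: Pd-catalysed formate reduction of an alkenyl triflate (Cacchi) replaces OTf by H through oxidative addition, formate-to-hydride exchange with loss of CO2 and C–H reductive elimination, leaving the diene and both stereocentres unchanged.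

Step 5
Reactants: 11 (5R,6S)-5-ethenyl-5-methyl-6-(prop-1-en-2-yl)cyclohexa-1,3-diene
Product: 13 (1S,4R,5S,6S)-5-ethenyl-5-methyl-6-(prop-1-en-2-yl)cyclohex-2-ene-1,4-diol, via endoperoxide 12 (not isolated)
Conditions: O2, TPP (cat.), visible light, CH2Cl2, −40 °C; then Zn, AcOH, 0 °C
Reagents that add atoms: dioxygen, O=O
Why: Photo-oxygenation of the cyclic diene places singlet oxygen on the face opposite the pseudo-axial C-10 methyl (α-face), and reductive O–O cleavage leaves both carbinols α (cis-1,4-diol), which sets C-9 and, provisionally, C-6.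

Step 6
Reactants: 13 (1S,4R,5S,6S)-5-ethenyl-5-methyl-6-(prop-1-en-2-yl)cyclohex-2-ene-1,4-diol; 14 (2S)-2-methylbutanoic acid
Product: 15 (1R,4R,5S,6S)-5-ethenyl-4-hydroxy-5-methyl-6-(prop-1-en-2-yl)cyclohex-2-en-1-yl (2S)-2-methylbutanoate
Conditions: PPh3, DIAD, toluene/THF, −20 → 0 °C
Reagents that add atoms: none
Why: Mitsunobu esterification activates only the C-6 carbinol (the C-9 carbinol is neopentyl) and the carboxylate displaces it with SN2 inversion (6α-OH to 6β-ester), installing the side chain and the final C-6 configuration in one operation.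

Step 7
Reactants: 15 (1R,4R,5S,6S)-5-ethenyl-4-hydroxy-5-methyl-6-(prop-1-en-2-yl)cyclohex-2-en-1-yl (2S)-2-methylbutanoate
Product: 16 7α,8α-epoxy-9α-hydroxy-10β-methyl-5β-(prop-1-en-2-yl)-10α-ethenylcyclohexan-6β-yl (2S)-2-methylbutanoate (5S,6S,7R,8S,9S,10S)
Conditions: VO(acac)2 (3 mol %), t-BuOOH (1.1 equiv), CH2Cl2, 0 °C
Reagents that add atoms: tert-butyl hydroperoxide, CC(C)(C)OO
Why: Hydroxyl-directed vanadium epoxidation (Sharpless–Michaelson) delivers oxygen from the 9α-vanadate syn to the ring alkene to give the 7α,8α-epoxide, the allylic alkene reacting far faster than the homoallylic vinyl or undirected isopropenyl group.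

Step 8
Reactants: 16 the 7α,8α-epoxy-9α-ol ester; 17 ethynylmagnesium bromide
Product: 18 7β-ethynyl-8α,9α-dihydroxy-10β-methyl-5β-(prop-1-en-2-yl)-10α-ethenylcyclohexan-6β-yl (2S)-2-methylbutanoate (5S,6S,7R,8R,9S,10S)
Conditions: 17 + Et2AlCl (gives Et2AlC≡CH, 4 equiv), toluene/THF, 0 → 25 °C; Rochelle-salt work-up
Reagents that add atoms: none
Why: Alkynylalane opening of a 2,3-epoxy alcohol at C-3 (here C-7): the aluminium alkoxide of 9-OH shields C-8 while external alkynylalane attacks C-7 anti (SN2, inversion), attack at C-8 being disfavoured inductively and by syn-axial contacts with the C-10 methyl and C-6 ester, so ethynyl ends 7β and the new carbinol 8α.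

Step 9
Reactants: 18 the 7β-ethynyl-8α,9α-diol ester; 19 carbon monoxide
Product: 20 (5S,6S,7S,8R,9S,10S)-9-hydroxy-6-[(2S)-2-methylbutanoyloxy]elema-1,3,11(13)-trien-12,8-olide
Conditions: PdCl2 (5 mol %), PPh3 (10 mol %), SnCl2 (5 mol %), CO (7 atm), MeCN, 70 °C
Reagents that add atoms: none
Why: Norton-type Pd-catalysed cyclocarbonylation of a homopropargylic alcohol: the 8-O-alkoxycarbonyl–Pd species adds syn across the alkyne and protonolysis releases the α-methylene-γ-butyrolactone, with trans fusion fixed by step 8 and five-ring closure on 8-OH preferred over six-ring closure on 9-OH.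

Step 10
Reactants: 20 (5S,6S,7S,8R,9S,10S)-9-hydroxy-6-[(2S)-2-methylbutanoyloxy]elema-1,3,11(13)-trien-12,8-olide
Product: 22 (5R,6S,7S,8R,9S,10S)-9-hydroxy-6-[(2S)-2-methylbutanoyloxy]-15-oxoelema-1,3,11(13)-trien-12,8-olide, via allylic alcohol 21 (not isolated)
Conditions: SeO2 (0.3 equiv), t-BuOOH (2 equiv), CH2Cl2, 25 °C; then MnO2, 25 °C
Reagents that add atoms: selenium dioxide, O=[Se]=O; tert-butyl hydroperoxide, CC(C)(C)OO
Why: Sharpless SeO2/TBHP allylic oxidation attacks the methyl of the isopropenyl group (the C-10 vinyl has no allylic hydrogen and the methylene lactone is electron-poor), and MnO2 then oxidises only the primary allylic alcohol 21 to the enal, with no stereocentre affected.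

Step 11
Reactants: 22 (5R,6S,7S,8R,9S,10S)-9-hydroxy-6-[(2S)-2-methylbutanoyloxy]-15-oxoelema-1,3,11(13)-trien-12,8-olide
Product: 23 (1R,5R,6S,7S,8R,9S,10S)-1,2-epoxy-9-hydroxy-6-[(2S)-2-methylbutanoyloxy]-15-oxoelema-3,11(13)-dien-12,8-olide (target)
Conditions: VO(acac)2 (5 mol %), t-BuOOH (1.5 equiv), CH2Cl2, 0 → 25 °C
Reagents that add atoms: tert-butyl hydroperoxide, CC(C)(C)OO
Why: Hydroxyl-directed vanadium epoxidation of a homoallylic alcohol (Mihelich-type): in the chair-like vanadate transition state the axial 9α-oxygen reaches only the vinyl face exposed when the C=C lies over the C-10–C-5 bond, giving the 1R oxirane, while the enal and methylene-lactone alkenes are electron-poor and inert.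

**Compound list**
1 | 2-methylcyclopent-2-en-1-one | CC1=CCCC1=O | starting material
2 | prop-1-en-2-ylmagnesium bromide | CC(=C)[Mg]Br | starting material
3 | bromoethene (vinyl bromide) | C=CBr | starting material
4 | bromomagnesium (3S)-2-methyl-3-(prop-1-en-2-yl)cyclopent-1-en-1-olate | CC1=C(O[Mg]Br)CC[C@H]1C(=C)C | intermediate
5 | (2S,3S)-2-ethenyl-2-methyl-3-(prop-1-en-2-yl)cyclopentan-1-one | C=C[C@]1(C)C(=O)CC[C@H]1C(=C)C | intermediate
6 | (4S,5S)-5-ethenyl-5-methyl-4-(prop-1-en-2-yl)cyclopent-2-en-1-one | C=C[C@]1(C)C(=O)C=C[C@H]1C(=C)C | intermediate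
7 | dibromomethane | BrCBr | starting material
8 | lithium (4S,5S)-1-(dibromomethyl)-5-ethenyl-5-methyl-4-(prop-1-en-2-yl)cyclopent-2-en-1-olate (C-1 epimers) | C=C[C@]1(C)C(O[Li])(C(Br)Br)C=C[C@H]1C(=C)C | intermediate
9 | lithium (5S,6S)-6-ethenyl-6-methyl-5-(prop-1-en-2-yl)cyclohexa-1,3-dien-1-olate | C=C[C@]1(C)C(O[Li])=CC=C[C@H]1C(=C)C | intermediate
10 | (5S,6S)-6-ethenyl-6-methyl-5-(prop-1-en-2-yl)cyclohexa-1,3-dien-1-yl trifluoromethanesulfonate | C=C[C@]1(C)C(OS(=O)(=O)C(F)(F)F)=CC=C[C@H]1C(=C)C | intermediate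
11 | (5R,6S)-5-ethenyl-5-methyl-6-(prop-1-en-2-yl)cyclohexa-1,3-diene | C=C[C@]1(C)C=CC=C[C@H]1C(=C)C | intermediate
12 | 7-ethenyl-7-methyl-8-(prop-1-en-2-yl)-2,3-dioxabicyclo[2.2.2]oct-5-ene, peroxide bridge on the α-face (anti to the C-10 methyl) | C=C[C@]1(C)[C@H]2C=C[C@H](OO2)[C@H]1C(=C)C | intermediate
13 | (1S,4R,5S,6S)-5-ethenyl-5-methyl-6-(prop-1-en-2-yl)cyclohex-2-ene-1,4-diol | C=C[C@]1(C)[C@H](O)C=C[C@H](O)[C@H]1C(=C)C | intermediate
14 | (2S)-2-methylbutanoic acid | CC[C@H](C)C(=O)O | starting material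
15 | (1R,4R,5S,6S)-5-ethenyl-4-hydroxy-5-methyl-6-(prop-1-en-2-yl)cyclohex-2-en-1-yl (2S)-2-methylbutanoate | C=C[C@]1(C)[C@H](O)C=C[C@@H](OC(=O)[C@@H](C)CC)[C@H]1C(=C)C | intermediate
16 | 7α,8α-epoxy-9α-hydroxy-10β-methyl-5β-(prop-1-en-2-yl)-10α-ethenylcyclohexan-6β-yl (2S)-2-methylbutanoate (5S,6S,7R,8S,9S,10S) | C=C[C@]1(C)[C@H](O)[C@@H]2O[C@@H]2[C@@H](OC(=O)[C@@H](C)CC)[C@H]1C(=C)C | intermediate
17 | ethynylmagnesium bromide | C#C[Mg]Br | starting material
18 | 7β-ethynyl-8α,9α-dihydroxy-10β-methyl-5β-(prop-1-en-2-yl)-10α-ethenylcyclohexan-6β-yl (2S)-2-methylbutanoate (5S,6S,7R,8R,9S,10S) | C=C[C@]1(C)[C@H](O)[C@H](O)[C@@H](C#C)[C@@H](OC(=O)[C@@H](C)CC)[C@H]1C(=C)C | intermediate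
19 | carbon monoxide | [C-]#[O+] | starting material
20 | (5S,6S,7S,8R,9S,10S)-9-hydroxy-6-[(2S)-2-methylbutanoyloxy]elema-1,3,11(13)-trien-12,8-olide | C=C1C(=O)O[C@@H]2[C@@H]1[C@@H](OC(=O)[C@@H](C)CC)[C@@H](C(=C)C)[C@](C)(C=C)[C@@H]2O | intermediate
21 | (5S,6S,7S,8R,9S,10S)-9,15-dihydroxy-6-[(2S)-2-methylbutanoyloxy]elema-1,3,11(13)-trien-12,8-olide | C=C1C(=O)O[C@@H]2[C@@H]1[C@@H](OC(=O)[C@@H](C)CC)[C@@H](C(=C)CO)[C@](C)(C=C)[C@@H]2O | intermediate
22 | (5R,6S,7S,8R,9S,10S)-9-hydroxy-6-[(2S)-2-methylbutanoyloxy]-15-oxoelema-1,3,11(13)-trien-12,8-olide | C=C1C(=O)O[C@@H]2[C@@H]1[C@@H](OC(=O)[C@@H](C)CC)[C@@H](C(=C)C=O)[C@](C)(C=C)[C@@H]2O | intermediate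
23 | (1R,5R,6S,7S,8R,9S,10S)-1,2-epoxy-9-hydroxy-6-[(2S)-2-methylbutanoyloxy]-15-oxoelema-3,11(13)-dien-12,8-olide | C=C1C(=O)O[C@@H]2[C@@H]1[C@@H](OC(=O)[C@@H](C)CC)[C@@H](C(=C)C=O)[C@](C)([C@@H]1CO1)[C@@H]2O | target

**Totals**
Total step count: 11. Longest linear sequence: 11 steps (from 1).

**Three steps most likely to fail**

Step 1 (the proposed new tandem reaction). The hindered, fully substituted magnesium enolate may not transmetalate to palladium, or reductive elimination to the quaternary centre may be slow. Fallback with known chemistry: it sets out from 4 (made from 1 and 2 as in step 1) and comes back at 5. The enolate is quenched with acetaldehyde in an established conjugate-addition/aldol tandem to give (2R,3S)-2-(1-hydroxyethyl)-2-methyl-3-(prop-1-en-2-yl)cyclopentan-1-one F1 (carbinol epimers, new group again anti to the isopropenyl). Burgess dehydration of F1, which can only eliminate towards the methyl group because C-2 is quaternary, then gives 5. This costs one extra step.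

Step 3 (ring expansion). The γ-hydrogen of enone 6 is doubly allylic, so base-induced dienolisation may compete with addition of LiCHBr2, and some migration of the quaternary carbon instead of the alkenyl carbon cannot be excluded. Fallback: it sets out from 5 (omitting 6) and comes back at 10. Sc(OTf)3-catalysed homologation of 5 with trimethylsilyldiazomethane (methylene migration) gives {[(5S,6S)-6-ethenyl-6-methyl-5-(prop-1-en-2-yl)cyclohex-1-en-1-yl]oxy}trimethylsilane F2. Saegusa oxidation with Pd(OAc)2 gives (5S,6S)-6-ethenyl-6-methyl-5-(prop-1-en-2-yl)cyclohex-2-en-1-one F3. γ-Deprotonation of F3 with LiHMDS regenerates dienolate 9, which is triflated with PhNTf2 to 10. This costs two extra steps.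

Step 11 (directed epoxidation of the vinyl group). The facial selectivity rests on a transition-state model for a neopentyl homoallylic alcohol, and the aldehyde must survive the peroxide. Fallback: it sets out from 22 and comes back at 23. Undirected epoxidation with dimethyldioxirane, for which the vinyl group is the only electron-rich alkene left, gives the 1RS-epoxide mixture F4. Jacobsen hydrolytic kinetic resolution with the (salen)Co(III)OAc enantiomer that hydrolyses the 1S epimer converts that epimer into the (1S)-1,2-diol F5 and leaves 23.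

Further compounds
F1 | step 1 | (2R,3S)-2-(1-hydroxyethyl)-2-methyl-3-(prop-1-en-2-yl)cyclopentan-1-one (carbinol epimers) | CC(O)[C@]1(C)C(=O)CC[C@H]1C(=C)C
F2 | step 3 | {[(5S,6S)-6-ethenyl-6-methyl-5-(prop-1-en-2-yl)cyclohex-1-en-1-yl]oxy}trimethylsilane | C=C[C@]1(C)C(O[Si](C)(C)C)=CCC[C@H]1C(=C)C
F3 | step 3 | (5S,6S)-6-ethenyl-6-methyl-5-(prop-1-en-2-yl)cyclohex-2-en-1-one | C=C[C@]1(C)C(=O)C=CC[C@H]1C(=C)C
F4 | step 11 | 1RS-epoxide mixture (23 and its C-1 epimer) | C=C1C(=O)O[C@@H]2[C@@H]1[C@@H](OC(=O)[C@@H](C)CC)[C@@H](C(=C)C=O)[C@](C)(C1CO1)[C@@H]2O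
F5 | step 11 | (1S)-1,2-diol from hydrolysis of the 1S-epoxide | C=C1C(=O)O[C@@H]2[C@@H]1[C@@H](OC(=O)[C@@H](C)CC)[C@@H](C(=C)C=O)[C@](C)([C@H](O)CO)[C@@H]2O
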